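**Strategy.** Ring B (C5–C10, labdane numbering) is opened at C6–C7 and C5–C10: an intramolecular Diels–Alder reaction of an acyclic triene closes rings A and B in one operation. The dienophile is the vinyl group C5=C6 on the quaternary carbon C4; the diene C7=C8–C9=C10 is a Z-1,2-bis(silyloxy)diene. The step exploits the C7 hydroxyl and the sp2 carbon C8 of ring B, which map onto the two diene oxygens. C4, set by copper-catalysed allylic alkynylation, is the only stereocentre of the precursor; its slim alkynyl group sits axial on the chair tether and relays C5, C10 and C7, and C9 follows by protonation. Afterwards the alkyne becomes the homoprenyl chain and the C8 enol ether the exocyclic methylene.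

Key step: step 11

Numbering remark: decalin compounds are named on the labdane skeleton (C17 on C8, C18 = 4α-methyl, C19 = carbon on the 4β bond, C20 = 10β-methyl, C11–C15 = side chain on C9); open-chain precursors use the same atom numbers in the text.
Assumption: starting materials 1, 6, 9, 14, 18 and 26 are taken as catalogue compounds.

Step 1
Reactants: 1 5-chloropent-1-yne
Product: 4 (2E)-6-chloro-3-methylhex-2-en-1-ol, via alkenylalane 2 (not isolated), via lithium alkenylaluminate 3 (not isolated)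
Conditions: Me3Al (2.5 equiv), Cp2ZrCl2 (0.25 equiv), CH2Cl2, 0 °C to rt; then n-BuLi, THF, −78 °C; (CH2O)n, rt
Reagents that add atoms: trimethylaluminium, C[Al](C)C; paraformaldehyde (as formaldehyde), C=O
Why: Negishi zirconium-catalysed carboalumination adds methyl and aluminium syn across the terminal alkyne with methyl on the internal carbon, and hydroxymethylation of the derived aluminate occurs with retention, so the E trisubstituted allylic alcohol should form.

Step 2
Reactants: 4 (2E)-6-chloro-3-methylhex-2-en-1-ol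
Product: 5 (2E)-6-chloro-3-methylhex-2-en-1-yl diethyl phosphate
Conditions: ClP(O)(OEt)2, Et3N, DMAP (cat.), CH2Cl2, 0 °C
Reagents that add atoms: diethyl chlorophosphate, CCOP(=O)(Cl)OCC
Why: Phosphorylation of the primary allylic alcohol with a chlorophosphate under amine base gives the leaving group needed for SN2′ substitution and does not touch the alkyl chloride.

Step 3
Reactants: 5 allylic phosphate; 6 ethynyl(trimethyl)silane
Product: 8 [(3S)-3-(3-chloropropyl)-3-methylpent-4-en-1-yn-1-yl]trimethylsilane, via alkynylalane 7 (not isolated)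
Conditions: 6, (i-Bu)2AlH, Et3N (5 mol %), hexane, 0 °C to rt; then 5, CuCl2·2H2O (5 mol %), chiral sulfonate-bearing imidazolinium salt (NHC precursor, 5.5 mol %, enantiomer that delivers S), THF, −15 °C
Reagents that add atoms: none
Why: Copper-catalysed enantioselective allylic substitution (SN2′) with an alkynylaluminium reagent on an E trisubstituted allylic phosphate creates the quaternary carbon C4 bearing vinyl, alkynyl and methyl groups, the face being chosen by the chiral NHC–copper catalyst whose enantiomer is selected to give S.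

Step 4
Reactants: 8 enyne chloride; 9 but-3-yn-1-ol
Product: 11 (8S)-8-ethenyl-8-methyl-10-(trimethylsilyl)deca-3,9-diyn-1-ol, via dilithiated butynol 10 (not isolated)
Conditions: 9, n-BuLi (2.1 equiv), THF, −78 to 0 °C; then 8, NaI (0.2 equiv), DMPU, rt to 45 °C
Reagents that add atoms: none
Why: SN2 alkylation of the acetylide carbon of the alkynol dianion by the primary chloride (iodide exchange in situ) is far faster than O-alkylation of the lithium alkoxide and leaves the silylalkyne and the stereocentre untouched.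

Step 5
Reactants: 11 diynol
Product: 13 (3E,8S)-8-ethenyl-3-iodo-4,8-dimethyl-10-(trimethylsilyl)dec-3-en-9-yn-1-ol, via alkenylmagnesium adduct 12 (not isolated)
Conditions: MeMgBr (4 equiv), Fe(acac)3 (0.2 equiv), THF, −78 to 0 °C; then I2, −78 °C to rt
Reagents that add atoms: methylmagnesium bromide, C[Mg]Br; iodine, II
Why: Alkoxide-directed iron-catalysed syn-carbomagnesiation of the homopropargylic alcohol delivers methyl to the distal and magnesium to the proximal alkyne carbon, and iodinolysis with retention gives the tetrasubstituted E iodoalkene with iodine cis to the new methyl, while the undirected silylalkyne stays.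

Step 6
Reactants: 13 iodoalkenol; 14 2-{[tert-butyl(dimethyl)silyl]oxy}-N-methoxy-N-methylacetamide
Product: 16 (3E,8S)-1-{[tert-butyl(dimethyl)silyl]oxy}-8-ethenyl-3-(2-hydroxyethyl)-4,8-dimethyl-10-(trimethylsilyl)dec-3-en-9-yn-2-one, via alkenyllithium 15 (not isolated)
Conditions: t-BuLi (3.2 equiv), Et2O, −78 °C; then 14, −78 to −20 °C; aq. NH4Cl
Reagents that add atoms: none
Why: Iodine–lithium exchange gives a configurationally stable alkenyllithium that is acylated once by the Weinreb amide through its stable chelated adduct, so the alkene geometry (acyl group cis to the C10 methyl) is kept.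

Step 7
Reactants: 16 hydroxy enone
Product: 17 (3E,8S)-1-{[tert-butyl(dimethyl)silyl]oxy}-8-ethenyl-3-(2-iodoethyl)-4,8-dimethyl-10-(trimethylsilyl)dec-3-en-9-yn-2-one
Conditions: PPh3, I2, imidazole, CH2Cl2, 0 °C
Reagents that add atoms: iodine, II
Why: Appel iodination converts the primary alcohol under nearly neutral conditions, which avoids elimination toward the cross-conjugated dienone and leaves the silyl ether intact.

Step 8
Reactants: 18 methyl 3-oxobutanoate
Product: 19 methyl (2E)-3-{[(trifluoromethyl)sulfonyl]oxy}but-2-enoate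
Conditions: Tf2O, aq. Me4NOH, hexane, 5 °C
Reagents that add atoms: trifluoromethanesulfonic anhydride, O=S(=O)(OS(=O)(=O)C(F)(F)F)C(F)(F)F
Why: O-Triflation of the β-keto ester enolate with a non-coordinating tetramethylammonium counter-ion goes through the extended enolate and should give the E enol triflate (triflate trans to the ester).

Step 9
Reactants: 17 iodo enone; 19 enol triflate
Product: 21 methyl (2E,6E,11S)-6-({[tert-butyl(dimethyl)silyl]oxy}acetyl)-11-ethenyl-3,7,11-trimethyl-13-(trimethylsilyl)trideca-2,6-dien-12-ynoate, via alkylzinc iodide 20 (not isolated)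
Conditions: Zn dust (activated with TMSCl and 1,2-dibromoethane), DMA, 35 °C; then 19, Pd(dppf)Cl2 (5 mol %), THF, rt to 45 °C
Reagents that add atoms: none
Why: Zinc insertion into the primary iodide tolerates ketone and ester, and the Negishi sp3–sp2 coupling proceeds with retention at the enol triflate, which sets the 13E enoate.

Step 10
Reactants: 21 enone ester
Product: 22 methyl (2E,6E,11S)-6-[(1Z)-2-{[tert-butyl(dimethyl)silyl]oxy}-1-{[tri(propan-2-yl)silyl]oxy}ethenyl]-11-ethenyl-3,7,11-trimethyl-13-(trimethylsilyl)trideca-2,6-dien-12-ynoate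
Conditions: TIPSOTf, Et3N, CH2Cl2, −78 to 0 °C
Reagents that add atoms: tri(propan-2-yl)silyl trifluoromethanesulfonate, CC(C)[Si](OS(=O)(=O)C(F)(F)F)(C(C)C)C(C)C
Why: Soft enolisation with silyl triflate and amine silylates the ketone toward its only α-CH2 (C7) to give the cross-conjugated 2-silyloxydiene, the Z enol ether (both oxygens cis) being favoured by dipole and steric effects, and only this isomer can react in step 11.

Step 11
Reactants: 22 bis(silyloxy) triene
Product: 23 methyl (13E)-7α-{[tert-butyl(dimethyl)silyl]oxy}-8-{[tri(propan-2-yl)silyl]oxy}-19-[(trimethylsilyl)methylidyne]labda-8,13-dien-15-oate (4α-CH3; 4β-C≡C–SiMe3; 5α-H; 10β-CH3)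
Conditions: toluene (0.01 M), BHT, Et3N (0.1 equiv), silylated sealed tube, 200 °C
Reagents that add atoms: none
Why: A thermal, concerted, suprafacial [4+2] cycloaddition (type 1 intramolecular Diels–Alder reaction of a 1,3,9-decatriene; closest known class: thermal cyclisations of 2-silyloxy-1,3,9-decatrienes onto unactivated terminal alkenes) joins the diene C7=C8–C9=C10 and the vinyl group C5=C6, forming C6–C7 and C5–C10 together. Ring B is the cyclohexene made by the cycloaddition itself, and ring A closes through the C5–C10 bond as the four-carbon tether C1–C4 folds into a six-membered chair, helped by the gem-disubstitution at C4. The anti (trans-fused) transition state should be preferred because the tether is E on C10 and the C9 substituent clashes with the tether in the syn arrangement, which sets 5α-H against the 10β-methyl. C7 follows from the Z enol ether: its silyloxy group lies outside on the diene and ends cis to the C10–C1 bond, that is 7α. The C4 centre decides the face, since the rod-like silylethynyl group (small A value) takes the axial site syn to the C10 methyl while the 4-methyl stays equatorial, so C5, C7 and C10 are relayed from C4. The step needs the alkene and not the silylalkyne as 2π partner (the silyl-bearing carbon would have to bond to the hindered C7) and cycloaddition ahead of a 1,5-hydrogen shift from the inside C10 methyl.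

Step 12
Reactants: 23 cycloadduct
Product: 25 methyl (13E)-7α-{[tert-butyl(dimethyl)silyl]oxy}-19-methylidene-8-{[tri(propan-2-yl)silyl]oxy}labda-8,13-dien-15-oate (4β-vinyl), via terminal alkyne 24 (not isolated)
Conditions: K2CO3, MeOH/THF, rt; then Pd/CaCO3 poisoned with Pb(OAc)2, quinoline, H2 (1 atm), rt
Reagents that add atoms: none
Why: Methanolysis cleaves the C(sp)–Si bond only, and Lindlar semi-hydrogenation stops at the monosubstituted alkene while the trisubstituted enoate and the tetrasubstituted enol ether are not reduced.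

Step 13
Reactants: 25 vinyl compound; 26 1-bromo-2-methylprop-1-ene
Product: 28 methyl (13E)-7α-{[tert-butyl(dimethyl)silyl]oxy}-19-(3-methylbut-2-en-1-yl)-8-{[tri(propan-2-yl)silyl]oxy}labda-8,13-dien-15-oate, via alkylborane 27 (not isolated)
Conditions: 9-BBN (1.5 equiv), THF, rt to 40 °C; then 26, Pd(dppf)Cl2 (5 mol %), K3PO4 (3 M aq.), DMF, 50 °C
Reagents that add atoms: none
Why: 9-BBN hydroborates only the monosubstituted alkene at its terminal carbon, and the B-alkyl Suzuki–Miyaura coupling with the alkenyl bromide completes the homoprenyl chain without touching the enol ether or the ester.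

Step 14
Reactants: 28 homoprenyl enol ether
Product: 29 methyl (13E)-7α-{[tert-butyl(dimethyl)silyl]oxy}-19-(3-methylbut-2-en-1-yl)-8-oxo-17-norlabd-13-en-15-oate (9α-H)
Conditions: TBAF (1.1 equiv), AcOH (1.5 equiv), THF, −20 to 0 °C
Reagents that add atoms: none
Why: Fluoride cleaves the silyl enol ether much faster than the secondary silyl ether, and the enolate is protonated at C9 on the α face anti to the C10 methyl (axial protonation), which gives 9α-H with the side chain equatorial, also the more stable epimer.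

Step 15
Reactants: 29 ketone
Product: 30 methyl (13E)-7α-{[tert-butyl(dimethyl)silyl]oxy}-19-(3-methylbut-2-en-1-yl)labda-8(17),13-dien-15-oate
Conditions: Zn, CH2Br2, TiCl4 (pre-formed reagent), THF/CH2Cl2, 0 °C to rt
Reagents that add atoms: dibromomethane, BrCBr
Why: Takai–Lombardo methylenation uses a non-basic titanium–zinc carbenoid that converts hindered enolisable ketones without epimerising C7 or C9 and does not attack the ester.

Step 16
Reactants: 30 silyl ether ester
Product: 32 (4R,5S,7R,9R,10S,13E)-7-hydroxy-19-(3-methylbut-2-en-1-yl)labda-8(17),13-dien-15-oic acid (CNP0169778.1), via hydroxy ester 31 (not isolated)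
Conditions: TBAF, THF, rt; then LiOH, MeOH/H2O, 45 °C; 1 M HCl to pH 4, 0 °C
Reagents that add atoms: lithium hydroxide (hydroxide oxygen of the acid), [Li+].[OH-]
Why: Fluoride desilylation frees the 7α-hydroxyl and saponification of the methyl ester with mild acidification gives the acid, neither step touching a stereocentre or the alkenes.

**Compound list**

1 | 5-chloropent-1-yne | C#CCCCCl | starting material
2 | [(1E)-5-chloro-2-methylpent-1-en-1-yl]dimethylalane | C[Al](C)/C=C(\C)CCCCl | intermediate (not isolated)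
3 | lithium butyl[(1E)-5-chloro-2-methylpent-1-en-1-yl]dimethylaluminate | [Li+].CCCC[Al-](C)(C)/C=C(\C)CCCCl | intermediate (not isolated)
4 | (2E)-6-chloro-3-methylhex-2-en-1-ol | OC/C=C(\C)CCCCl | intermediate
5 | (2E)-6-chloro-3-methylhex-2-en-1-yl diethyl phosphate | CCOP(=O)(OCC)OC/C=C(\C)CCCCl | intermediate
6 | ethynyl(trimethyl)silane | C#C[Si](C)(C)C | starting material
7 | bis(2-methylpropyl)[(trimethylsilyl)ethynyl]alane | CC(C)C[Al](CC(C)C)C#C[Si](C)(C)C | intermediate (not isolated)
8 | [(3S)-3-(3-chloropropyl)-3-methylpent-4-en-1-yn-1-yl]trimethylsilane | C=C[C@@](C)(C#C[Si](C)(C)C)CCCCl | intermediate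
9 | but-3-yn-1-ol | OCCC#C | starting material
10 | lithium 4-lithiobut-3-yn-1-olate | [Li]OCCC#C[Li] | intermediate (not isolated)
11 | (8S)-8-ethenyl-8-methyl-10-(trimethylsilyl)deca-3,9-diyn-1-ol | OCCC#CCCC[C@@](C)(C=C)C#C[Si](C)(C)C | intermediate
12 | bromomagnesium (3E,8S)-3-(bromomagnesio)-8-ethenyl-4,8-dimethyl-10-(trimethylsilyl)dec-3-en-9-yn-1-olate | Br[Mg]OCC/C([Mg]Br)=C(/C)CCC[C@@](C)(C=C)C#C[Si](C)(C)C | intermediate (not isolated)
13 | (3E,8S)-8-ethenyl-3-iodo-4,8-dimethyl-10-(trimethylsilyl)dec-3-en-9-yn-1-ol | OCC/C(I)=C(/C)CCC[C@@](C)(C=C)C#C[Si](C)(C)C | intermediate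
14 | 2-{[tert-butyl(dimethyl)silyl]oxy}-N-methoxy-N-methylacetamide | CON(C)C(=O)CO[Si](C)(C)C(C)(C)C | starting material
15 | lithium (3Z,8S)-8-ethenyl-3-lithio-4,8-dimethyl-10-(trimethylsilyl)dec-3-en-9-yn-1-olate | [Li]OCC/C([Li])=C(/C)CCC[C@@](C)(C=C)C#C[Si](C)(C)C | intermediate (not isolated)
16 | (3E,8S)-1-{[tert-butyl(dimethyl)silyl]oxy}-8-ethenyl-3-(2-hydroxyethyl)-4,8-dimethyl-10-(trimethylsilyl)dec-3-en-9-yn-2-one | OCC/C(C(=O)CO[Si](C)(C)C(C)(C)C)=C(/C)CCC[C@@](C)(C=C)C#C[Si](C)(C)C | intermediate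
17 | (3E,8S)-1-{[tert-butyl(dimethyl)silyl]oxy}-8-ethenyl-3-(2-iodoethyl)-4,8-dimethyl-10-(trimethylsilyl)dec-3-en-9-yn-2-one | ICC/C(C(=O)CO[Si](C)(C)C(C)(C)C)=C(/C)CCC[C@@](C)(C=C)C#C[Si](C)(C)C | intermediate
18 | methyl 3-oxobutanoate | COC(=O)CC(C)=O | starting material
19 | methyl (2E)-3-{[(trifluoromethyl)sulfonyl]oxy}but-2-enoate | COC(=O)/C=C(\C)OS(=O)(=O)C(F)(F)F | intermediate
20 | alkylzinc iodide of 17 (iodozincio in place of iodo) | I[Zn]CC/C(C(=O)CO[Si](C)(C)C(C)(C)C)=C(/C)CCC[C@@](C)(C=C)C#C[Si](C)(C)C | intermediate (not isolated)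
21 | methyl (2E,6E,11S)-6-({[tert-butyl(dimethyl)silyl]oxy}acetyl)-11-ethenyl-3,7,11-trimethyl-13-(trimethylsilyl)trideca-2,6-dien-12-ynoate | COC(=O)/C=C(\C)CC/C(C(=O)CO[Si](C)(C)C(C)(C)C)=C(/C)CCC[C@@](C)(C=C)C#C[Si](C)(C)C | intermediate
22 | methyl (2E,6E,11S)-6-[(1Z)-2-{[tert-butyl(dimethyl)silyl]oxy}-1-{[tri(propan-2-yl)silyl]oxy}ethenyl]-11-ethenyl-3,7,11-trimethyl-13-(trimethylsilyl)trideca-2,6-dien-12-ynoate | CC(C)(C)[Si](C)(C)O/C=C(O[Si](C(C)C)(C(C)C)C(C)C)/C(CC/C(C)=C/C(=O)OC)=C(\C)CCC[C@@](C)(C=C)C#C[Si](C)(C)C | intermediate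
23 | methyl (13E)-7α-{[tert-butyl(dimethyl)silyl]oxy}-8-{[tri(propan-2-yl)silyl]oxy}-19-[(trimethylsilyl)methylidyne]labda-8,13-dien-15-oate (5α-H, 10β-CH3, 4α-CH3) | CC(C)[Si](C(C)C)(C(C)C)OC=1[C@H](O[Si](C)(C)C(C)(C)C)C[C@H]2[C@@](C)(C#C[Si](C)(C)C)CCC[C@]2(C)C=1CC/C(C)=C/C(=O)OC | intermediate
24 | methyl (13E)-7α-{[tert-butyl(dimethyl)silyl]oxy}-19-methylidyne-8-{[tri(propan-2-yl)silyl]oxy}labda-8,13-dien-15-oate (4β-ethynyl) | CC(C)[Si](C(C)C)(C(C)C)OC=1[C@H](O[Si](C)(C)C(C)(C)C)C[C@H]2[C@@](C)(C#C)CCC[C@]2(C)C=1CC/C(C)=C/C(=O)OC | intermediate (not isolated)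
25 | methyl (13E)-7α-{[tert-butyl(dimethyl)silyl]oxy}-19-methylidene-8-{[tri(propan-2-yl)silyl]oxy}labda-8,13-dien-15-oate (4β-vinyl) | CC(C)[Si](C(C)C)(C(C)C)OC=1[C@H](O[Si](C)(C)C(C)(C)C)C[C@H]2[C@@](C)(C=C)CCC[C@]2(C)C=1CC/C(C)=C/C(=O)OC | intermediate
26 | 1-bromo-2-methylprop-1-ene | CC(C)=CBr | starting material
27 | methyl (13E)-19-[(9-borabicyclo[3.3.1]nonan-9-yl)methyl]-7α-{[tert-butyl(dimethyl)silyl]oxy}-8-{[tri(propan-2-yl)silyl]oxy}labda-8,13-dien-15-oate | CC(C)[Si](C(C)C)(C(C)C)OC=1[C@H](O[Si](C)(C)C(C)(C)C)C[C@H]2[C@@](C)(CCB3C4CCCC3CCC4)CCC[C@]2(C)C=1CC/C(C)=C/C(=O)OC | intermediate (not isolated)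
28 | methyl (13E)-7α-{[tert-butyl(dimethyl)silyl]oxy}-19-(3-methylbut-2-en-1-yl)-8-{[tri(propan-2-yl)silyl]oxy}labda-8,13-dien-15-oate | CC(C)[Si](C(C)C)(C(C)C)OC=1[C@H](O[Si](C)(C)C(C)(C)C)C[C@H]2[C@@](C)(CCC=C(C)C)CCC[C@]2(C)C=1CC/C(C)=C/C(=O)OC | intermediate
29 | methyl (13E)-7α-{[tert-butyl(dimethyl)silyl]oxy}-19-(3-methylbut-2-en-1-yl)-8-oxo-17-norlabd-13-en-15-oate (9α-H) | O=C1[C@H](O[Si](C)(C)C(C)(C)C)C[C@H]2[C@@](C)(CCC=C(C)C)CCC[C@]2(C)[C@H]1CC/C(C)=C/C(=O)OC | intermediate
30 | methyl (13E)-7α-{[tert-butyl(dimethyl)silyl]oxy}-19-(3-methylbut-2-en-1-yl)labda-8(17),13-dien-15-oate | C=C1[C@H](O[Si](C)(C)C(C)(C)C)C[C@H]2[C@@](C)(CCC=C(C)C)CCC[C@]2(C)[C@H]1CC/C(C)=C/C(=O)OC | intermediate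
31 | methyl (13E)-7α-hydroxy-19-(3-methylbut-2-en-1-yl)labda-8(17),13-dien-15-oate | C=C1[C@H](O)C[C@H]2[C@@](C)(CCC=C(C)C)CCC[C@]2(C)[C@H]1CC/C(C)=C/C(=O)OC | intermediate (not isolated)
32 | (4R,5S,7R,9R,10S,13E)-7-hydroxy-19-(3-methylbut-2-en-1-yl)labda-8(17),13-dien-15-oic acid | C=C1[C@H](O)C[C@H]2[C@@](C)(CCC=C(C)C)CCC[C@]2(C)[C@H]1CC/C(C)=C/C(=O)O | target

**Step count and risks**

Total step count: 16. Longest linear sequence: 15 steps (steps 1–7 and 9–16, from 5-chloropent-1-yne).

Step 11 (cycloaddition). The unactivated vinyl group and the fully substituted diene terminus may make ring closure so slow that the 1,5-hydrogen shift from the inside C10 methyl, loss of the enol ether, or leakage to the cis-fused or wrong-face adduct takes over. The fallback lowers the dienophile LUMO with a temporary nitro group; it sets out from enone 21 and returns at cycloadduct 23. The terminal vinyl group of 21 would be cleaved selectively (OsO4 cat., NaIO4, 2,6-lutidine, dioxane/H2O; the enone and enoate alkenes are electron-poor) to the aldehyde F1. A Henry reaction with nitromethane (KOt-Bu cat.) would give the nitro alcohol F2, and dehydration (MsCl, Et3N) the E nitroalkene F3. Silylation as in step 10 would give the nitro triene F4, which should undergo the same intramolecular [4+2] near room temperature to the 6α-nitro cycloadduct F5. Radical denitration (Bu3SnH, AIBN, toluene, 100 °C) would then give 23.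

Step 3 (allylic alkynylation). Enantioselectivity and SN2′ over SN2 selectivity may erode because the catalyst must tell a methyl from a primary alkyl group and the silylalkynyl aluminium reagent is less common. The fallback uses reagent-controlled epoxidation and stereospecific substitution; it sets out from allylic alcohol 4 and returns at 8. Sharpless epoxidation (Ti(OiPr)4, D-(−)-diethyl tartrate, t-BuOOH, 4 Å sieves, CH2Cl2, −20 °C) would give the epoxy alcohol F6. Opening at the tertiary carbon with inversion by Et2Al–C≡C–SiMe3 (from 6, n-BuLi and Et2AlCl, toluene, 0 °C) would give the diol F7. Glycol cleavage (NaIO4, THF/H2O) would give the α-quaternary aldehyde F8, and Wittig methylenation (Ph3P=CH2, THF) would give 8.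

Step 6 (acylation). Iodine–lithium exchange on the hindered alkoxide-bearing iodoalkene may be incomplete, and the γ-hydroxy enone 16 may close to a hemiketal or eliminate during the following iodination. The fallback introduces the acyl group last by a chromium-mediated addition that tolerates the ester; it sets out from 13 and returns at 21. Appel iodination of 13 would give the diiodide F9. Zinc insertion into its alkyl iodide only would give the alkylzinc reagent F10, and Negishi coupling with 19 (Pd(dppf)Cl2) the iodoalkene ester F11. Nozaki–Hiyama–Kishi addition to {[tert-butyl(dimethyl)silyl]oxy}acetaldehyde (CrCl2, NiCl2 cat., DMF/DMSO) would give the allylic alcohol F12 as a mixture of carbinol epimers, and Dess–Martin oxidation would give 21.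

Further compounds
F1 | step 11 | methyl (2E,6E,11R)-6-({[tert-butyl(dimethyl)silyl]oxy}acetyl)-11-formyl-3,7,11-trimethyl-13-(trimethylsilyl)trideca-2,6-dien-12-ynoate | COC(=O)/C=C(\C)CC/C(C(=O)CO[Si](C)(C)C(C)(C)C)=C(/C)CCC[C@@](C)(C=O)C#C[Si](C)(C)C
F2 | step 11 | nitro alcohol of F1 (1-hydroxy-2-nitroethyl in place of formyl, both carbinol epimers) | COC(=O)/C=C(\C)CC/C(C(=O)CO[Si](C)(C)C(C)(C)C)=C(/C)CCC[C@@](C)(C(O)C[N+](=O)[O-])C#C[Si](C)(C)C
F3 | step 11 | methyl (2E,6E,11S)-6-({[tert-butyl(dimethyl)silyl]oxy}acetyl)-3,7,11-trimethyl-11-[(E)-2-nitroethenyl]-13-(trimethylsilyl)trideca-2,6-dien-12-ynoate | COC(=O)/C=C(\C)CC/C(C(=O)CO[Si](C)(C)C(C)(C)C)=C(/C)CCC[C@@](C)(/C=C/[N+](=O)[O-])C#C[Si](C)(C)C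
F4 | step 11 | nitro triene (22 with (E)-2-nitroethenyl in place of ethenyl on C4) | CC(C)(C)[Si](C)(C)O/C=C(O[Si](C(C)C)(C(C)C)C(C)C)/C(CC/C(C)=C/C(=O)OC)=C(\C)CCC[C@@](C)(/C=C/[N+](=O)[O-])C#C[Si](C)(C)C
F5 | step 11 | 6α-nitro derivative of cycloadduct 23 | CC(C)[Si](C(C)C)(C(C)C)OC=1[C@H](O[Si](C)(C)C(C)(C)C)[C@H]([N+](=O)[O-])[C@H]2[C@@](C)(C#C[Si](C)(C)C)CCC[C@]2(C)C=1CC/C(C)=C/C(=O)OC
F6 | step 3 | [(2R,3R)-3-(3-chloropropyl)-3-methyloxiran-2-yl]methanol | OC[C@H]1O[C@]1(C)CCCCl
F7 | step 3 | (2S,3R)-3-(3-chloropropyl)-3-methyl-5-(trimethylsilyl)pent-4-yne-1,2-diol | OC[C@@H](O)[C@@](C)(C#C[Si](C)(C)C)CCCCl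
F8 | step 3 | (2R)-5-chloro-2-methyl-2-[(trimethylsilyl)ethynyl]pentanal | O=C[C@@](C)(C#C[Si](C)(C)C)CCCCl
F9 | step 6 | [(3S,7E)-3-ethenyl-8,10-diiodo-3,7-dimethyldec-7-en-1-yn-1-yl]trimethylsilane | ICC/C(I)=C(/C)CCC[C@@](C)(C=C)C#C[Si](C)(C)C
F10 | step 6 | alkylzinc iodide of F9 (iodozincio at the primary carbon) | I[Zn]CC/C(I)=C(/C)CCC[C@@](C)(C=C)C#C[Si](C)(C)C
F11 | step 6 | methyl (2E,6E,11S)-11-ethenyl-6-iodo-3,7,11-trimethyl-13-(trimethylsilyl)trideca-2,6-dien-12-ynoate | COC(=O)/C=C(\C)CC/C(I)=C(/C)CCC[C@@](C)(C=C)C#C[Si](C)(C)C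
F12 | step 6 | methyl (2E,6E,11S)-6-(2-{[tert-butyl(dimethyl)silyl]oxy}-1-hydroxyethyl)-11-ethenyl-3,7,11-trimethyl-13-(trimethylsilyl)trideca-2,6-dien-12-ynoate (both carbinol epimers) | COC(=O)/C=C(\C)CC/C(C(O)CO[Si](C)(C)C(C)(C)C)=C(/C)CCC[C@@](C)(C=C)C#C[Si](C)(C)C
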